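The numbers of this flask are made up; the rest is arithmetic.

If you mean to repeat these runs, read the charges first and keep your eye on two fractions, substrate and target.

common to all: reagent 16.5 mM; free catalyst 0.11 mM
- south-west: substrate 11 mM; one stirred flow tank at steady state, fed with the mixture as stated, mean residence time 24.0 s
- north: substrate 11 mM; a closed flask charged with all of it at once and left for 8.0 s; time 8.0 s
- south-east: substrate 11 mM (fed, over 4.00 s); a stirred flask in which substrate is dosed at a steady rate over 4.00 s without added volume, worked up at 8.0 s; time 8.0 s
- south: substrate 11 mM; a single well-mixed tank run continuously and read at steady state, 8.0 s in it on average

1. the set-up with the highest amount of target at the outlet or at the end, in percent of the substrate put in ("none" if the first two lie within 2 percentage points) (south-west / north / south-east / south / none)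
2. amount of target at the outlet or at the end, in percent of the substrate put in, south-west
3. amount of target at the outlet or at the end, in percent of the substrate put in, north
4. amount of target at the outlet or at the end, in percent of the substrate put in, south-east
5. amount of target at the outlet or at the end, in percent of the substrate put in, south

- the stated concentrations are those of everything mixed, before any reaction; amounts are the same in each set-up
- the feed brings no volume worth counting
- run time (north): 8.0 s

    substrate + free catalyst ⇌ free catalyst + open intermediate (K1 = 1.51, k1 = 1310 /M/s)
    free catalyst + open intermediate ⇌ catalyst intermediate (K2 = 1830 /M, k2 = 1540 /M/s)
    reagent + catalyst intermediate ⇌ free catalyst + target (K3 = 0.32, k3 = 395 /M/s)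

Start with the substrate line. Substrate is charged at 11 mM against 16.5 mM of reagent, so it is the limiting reagent; count everything as a fraction of its charge. Substrate, open intermediate, catalyst intermediate and target add up to one, but catalyst intermediate cannot exceed the catalyst charge, 1.00% of the substrate charge.

Now take the catalyst line. Step one opens substrate with free catalyst at rate constant 1310 /M/s, and that gives 6.94 s with the catalyst as charged; call this the catalyst clock, the mean time substrate lasts against the forward step of step one.

Then read the time lines in clocks. The south-west tank holds 3.46 clocks on average, more than the 1.15 of the north flask, so commit to the south-west tank as the best set-up. In the south-east flask, the last substrate dosed sees 0.576 clocks, fewer than in the north flask.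

Reckon the south-west tank by hand, counting forward steps, no way back and the catalyst as charged. Substrate falls to 22.4% and target reaches 62.3%. Hold this yield loosely, for the reckoning leaves the ways back out.

The forecast names south-west as best, with 28.5% there, 14.5% in north, 10.5% in south-east and 12.7% in south, on these grounds: “Contact time therefore decides the ranking”.

The simulation gives south-west as best, with 28.7% there, 14.3% in north, 10.5% in south-east and 12.7% in south.

Hold the clock against the south-west tank: substrate stands at 48.4%, higher than the reckoned 22.4%, and target at 28.7%, lower than the reckoned 62.3%. So the clocks put the south-west tank first, as the simulation does, but the hand yield stood too high. In the south-east flask, the time given is the main reason for its low yield: 1.15 clocks give 10.5%, while 11.5 clocks, at 80.0 s, give 66.6%.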